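**Retrosynthetic overview**

1. Germacrane numbering is used: C8 carries the lactone oxygen, C7 is the ring fusion, C6 the acyloxy carbon, C2 and C9 the carbinols, and C4=C5 and C1=C10 are the Z-alkenes.
2. Late stage: the C6 ester and the two silyl ethers are removed to give the macrocyclic C6 alcohol.
3. Key disconnection: C6–C7, the farnesyl C1–C10 bond of germacrene biogenesis. In the forward direction a lactone-embedded allyl metal (C13–C11=C7) attacks the C6 enal, which closes the ring, creates C6 and C7 and releases the C11=C13 methylene in one step.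
4. The acyclic (Z,Z)-farnesane-type chain is cut at C8–C9 (vinylogous aldol of a 2-silyloxyfuran carrying C7, C8, C11–C13), at C9–C10 (formylation) and at C2–C3 (vinylogous aldol/lactonisation of a senecioate dienolate with but-2-ynal).
5. Ring order: a temporary δ-lactone (fixes C2 and the Z C4=C5 alkene, then opened), the γ-lactone as a butenolide derived from a furan, and the ten-membered carbocycle last.

Assumption: the Tol-BINAP (step 2) and BINOL (step 8) enantiomers written are those expected to give the drawn configurations; if either sense is opposite on these substrates, the mirror-image ligand is used and nothing else changes.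

**Route**

Step 1
Reactants: 1 methyl 3-methylbut-2-enoate
Product: 2 [(1-methoxy-3-methylbuta-1,3-dien-1-yl)oxy]trimethylsilane
Conditions: LiN(iPr)2, THF, −78 °C; Me3SiCl, −78 °C → rt
Reagents that add atoms: chlorotrimethylsilane C[Si](C)(C)Cl
Why: Kinetic γ-deprotonation of the senecioate and O-silylation of the extended enolate give the silyl dienolate (silyl ketene acetal formation).

Step 2
Reactants: 2 [(1-methoxy-3-methylbuta-1,3-dien-1-yl)oxy]trimethylsilane; 3 but-2-ynal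
Product: 5 (6S)-4-methyl-6-(prop-1-yn-1-yl)-5,6-dihydro-2H-pyran-2-one, via copper aldolate 4 (not isolated)
Conditions: Cu(OTf)2 (10 mol %), (S)-Tol-BINAP (11 mol %), Bu4N[Ph3SiF2] (20 mol %), THF, −40 °C → rt
Reagents that add atoms: none
Why: Catalytic asymmetric vinylogous Mukaiyama aldol reaction through a Tol-BINAP-bound copper dienolate that selects one aldehyde face (sets C2 as S), after which the aldolate acylates itself, a lactonisation possible only for the Z-alkene and therefore fixing the C4=C5 geometry.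

Step 3
Reactants: 5 (6S)-4-methyl-6-(prop-1-yn-1-yl)-5,6-dihydro-2H-pyran-2-one
Product: 7 (2Z,5S,6Z)-7-iodo-3-methylocta-2,6-diene-1,5-diol, via alkenylalanate 6 (not isolated)
Conditions: NaAlH2(OCH2CH2OMe)2 (5 equiv), THF, 0 °C → rt; EtOAc; I2, −78 → 0 °C
Reagents that add atoms: iodine [I][I]
Why: Hydride reduction opens the lactone to the Z-allylic alkoxide and the freed propargylic alkoxide directs trans-hydroalumination of the alkyne, so iodinolysis of the cyclic alanate gives the alkenyl iodide with iodine cis to C2 (directed hydroalumination–iodination).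

Step 4
Reactants: 7 (2Z,5S,6Z)-7-iodo-3-methylocta-2,6-diene-1,5-diol
Product: 8 (2Z,5S,6Z)-1,5-bis[(tert-butyldimethylsilyl)oxy]-7-iodo-3-methylocta-2,6-diene
Conditions: TBSCl, imidazole, DMF, rt
Reagents that add atoms: tert-butyldimethylsilyl chloride CC(C)(C)[Si](C)(C)Cl
Why: Standard silylation protects both hydroxyls as ethers that survive the organolithium and Lewis acid steps and can later be distinguished as primary and secondary.

Step 5
Reactants: 8 (2Z,5S,6Z)-1,5-bis[(tert-butyldimethylsilyl)oxy]-7-iodo-3-methylocta-2,6-diene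
Product: 10 (2Z,4S,6Z)-4,8-bis[(tert-butyldimethylsilyl)oxy]-2,6-dimethylocta-2,6-dienal, via alkenyllithium 9 (not isolated)
Conditions: t-BuLi (2.1 equiv), Et2O, −78 °C, 10 min; DMF, −78 → −20 °C; H2O
Reagents that add atoms: N,N-dimethylformamide CN(C)C=O
Why: Iodine–lithium exchange proceeds with retention of alkene geometry and Bouveault-type formylation with DMF installs C9 as the Z-enal, the short cold contact time outrunning 1,4-silyl migration.

Step 6
Reactants: 11 furan-3-ylmethanol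
Product: 12 tert-butyl(furan-3-ylmethoxy)dimethylsilane
Conditions: TBSCl, imidazole, CH2Cl2, rt
Reagents that add atoms: tert-butyldimethylsilyl chloride CC(C)(C)[Si](C)(C)Cl
Why: Routine silylation of the primary alcohol.

Step 7
Reactants: 12 tert-butyl(furan-3-ylmethoxy)dimethylsilane
Product: 14 tert-butyldimethyl({2-[(trimethylsilyl)oxy]furan-3-yl}methoxy)silane, via 2-furyllithium 13 (not isolated)
Conditions: n-BuLi, Et2O, −78 → 0 °C; Me3SiOOSiMe3, −78 °C → rt
Reagents that add atoms: bis(trimethylsilyl) peroxide C[Si](C)(C)OO[Si](C)(C)C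
Why: The ether oxygen directs lithiation to the adjacent furan 2-position and the furyllithium attacks the O–O bond of the silyl peroxide (electrophilic silyloxylation), giving the dienol silyl ether of the 3-substituted butenolide.

Step 8
Reactants: 10 (2Z,4S,6Z)-4,8-bis[(tert-butyldimethylsilyl)oxy]-2,6-dimethylocta-2,6-dienal; 14 tert-butyldimethyl({2-[(trimethylsilyl)oxy]furan-3-yl}methoxy)silane
Product: 16 (5R)-3-{[(tert-butyldimethylsilyl)oxy]methyl}-5-[(1R,2Z,4S,6Z)-4,8-bis[(tert-butyldimethylsilyl)oxy]-1-hydroxy-2,6-dimethylocta-2,6-dien-1-yl]furan-2(5H)-one, via trimethylsilyl ether 15 (not isolated)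
Conditions: Ti(OiPr)4 (20 mol %), (S)-BINOL (20 mol %), Et2O, −20 °C; then citric acid, MeOH, 0 °C
Reagents that add atoms: none
Why: Vinylogous Mukaiyama aldol reaction in which the furan 5-position adds to the titanium–BINOL-activated enal, the catalyst choosing the aldehyde face and the usual threo preference of silyloxyfurans setting C8 and C9 (both R).

Step 9
Reactants: 16 (5R)-3-{[(tert-butyldimethylsilyl)oxy]methyl}-5-[(1R,2Z,4S,6Z)-4,8-bis[(tert-butyldimethylsilyl)oxy]-1-hydroxy-2,6-dimethylocta-2,6-dien-1-yl]furan-2(5H)-one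
Product: 17 (5R)-3-{[(tert-butyldimethylsilyl)oxy]methyl}-5-[(1R,2Z,4S,6Z)-1,4,8-tris[(tert-butyldimethylsilyl)oxy]-2,6-dimethylocta-2,6-dien-1-yl]furan-2(5H)-one
Conditions: TBSOTf, 2,6-lutidine, CH2Cl2, −78 °C
Reagents that add atoms: tert-butyldimethylsilyl triflate CC(C)(C)[Si](C)(C)OS(=O)(=O)C(F)(F)F
Why: Silylation of the hindered secondary alcohol with the silyl triflate and a weak hindered base leaves the base-sensitive C8 stereocentre of the butenolide untouched.

Step 10
Reactants: 17 (5R)-3-{[(tert-butyldimethylsilyl)oxy]methyl}-5-[(1R,2Z,4S,6Z)-1,4,8-tris[(tert-butyldimethylsilyl)oxy]-2,6-dimethylocta-2,6-dien-1-yl]furan-2(5H)-one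
Product: 18 (5R)-5-[(1R,2Z,4S,6Z)-1,4-bis[(tert-butyldimethylsilyl)oxy]-8-hydroxy-2,6-dimethylocta-2,6-dien-1-yl]-3-(hydroxymethyl)furan-2(5H)-one
Conditions: HF·pyridine, pyridine, THF, 0 °C
Reagents that add atoms: none
Why: Buffered fluoride cleaves the two unhindered primary silyl ethers much faster than the two secondary allylic ones (selective desilylation).

Step 11
Reactants: 18 (5R)-5-[(1R,2Z,4S,6Z)-1,4-bis[(tert-butyldimethylsilyl)oxy]-8-hydroxy-2,6-dimethylocta-2,6-dien-1-yl]-3-(hydroxymethyl)furan-2(5H)-one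
Product: 19 (2Z,5S,6Z,8R)-5,8-bis[(tert-butyldimethylsilyl)oxy]-8-[(2R)-4-(hydroxymethyl)-5-oxo-2,5-dihydrofuran-2-yl]-3,7-dimethylocta-2,6-dienal
Conditions: MnO2 (20 equiv), CH2Cl2, rt
Reagents that add atoms: none
Why: MnO2 oxidises the electron-rich Z-allylic alcohol to the enal without alkene isomerisation, while the hydroxymethyl group on the electron-poor butenolide alkene reacts far more slowly (chemoselective allylic oxidation).

Step 12
Reactants: 19 (2Z,5S,6Z,8R)-5,8-bis[(tert-butyldimethylsilyl)oxy]-8-[(2R)-4-(hydroxymethyl)-5-oxo-2,5-dihydrofuran-2-yl]-3,7-dimethylocta-2,6-dienal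
Product: 20 (2Z,5S,6Z,8R)-8-[(2R)-4-(bromomethyl)-5-oxo-2,5-dihydrofuran-2-yl]-5,8-bis[(tert-butyldimethylsilyl)oxy]-3,7-dimethylocta-2,6-dienal
Conditions: PPh3, NBS (slight excess, premixed), CH2Cl2, −30 → 0 °C
Reagents that add atoms: N-bromosuccinimide O=C1CCC(=O)N1Br
Why: Appel-type bromination through the alkoxyphosphonium bromide converts the primary allylic alcohol into the bromide under neutral conditions that spare the enal and the silyl ethers.

Step 13
Reactants: 20 (2Z,5S,6Z,8R)-8-[(2R)-4-(bromomethyl)-5-oxo-2,5-dihydrofuran-2-yl]-5,8-bis[(tert-butyldimethylsilyl)oxy]-3,7-dimethylocta-2,6-dienal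
Product: 22 (3aS,4R,5Z,8S,9Z,11R,11aR)-8,11-bis[(tert-butyldimethylsilyl)oxy]-4-hydroxy-6,10-dimethyl-3-methylidene-3a,4,7,8,11,11a-hexahydrocyclodeca[b]furan-2(3H)-one, via allylchromium 21 (not isolated)
Conditions: CrCl2 (8 equiv), THF/DMF, rt, syringe-pump addition to 2 mM; H2O
Reagents that add atoms: none
Why: Proposed new method: divalent chromium turns the allylic bromide into an allylchromium whose γ-carbon (C7, the butenolide β-carbon) adds to the tethered enal through a six-membered chair on the lactone face anti to the C8 side chain with the enal residue pseudo-equatorial, which closes the ten-membered ring, unveils the C11=C13 methylene and sets C7 (trans-fused, S) and C6 (R, the anti adduct expected from a γ-substituent locked trans to the CH2–metal terminus); closest known reaction type: intermolecular Barbier allylation of aldehydes with 3-(bromomethyl)furan-2(5H)-one and Nozaki–Hiyama–Kishi-type macrocyclisation of 2-(bromomethyl)acrylates onto enals in germacranolide synthesis.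

Step 14
Reactants: 22 (3aS,4R,5Z,8S,9Z,11R,11aR)-8,11-bis[(tert-butyldimethylsilyl)oxy]-4-hydroxy-6,10-dimethyl-3-methylidene-3a,4,7,8,11,11a-hexahydrocyclodeca[b]furan-2(3H)-one; 23 (2R)-2-methylbutanoic acid
Product: 24 (3aS,4R,5Z,8S,9Z,11R,11aR)-8,11-bis[(tert-butyldimethylsilyl)oxy]-6,10-dimethyl-3-methylidene-2-oxo-2,3,3a,4,7,8,11,11a-octahydrocyclodeca[b]furan-4-yl (2R)-2-methylbutanoate
Conditions: DCC, DMAP (cat.), CH2Cl2, 0 °C → rt
Reagents that add atoms: none
Why: Steglich esterification of the only free hydroxyl (C6) with the enantiopure acid under mild carbodiimide activation, which does not epimerise the simple α-methyl stereocentre.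

Step 15
Reactants: 24 (3aS,4R,5Z,8S,9Z,11R,11aR)-8,11-bis[(tert-butyldimethylsilyl)oxy]-6,10-dimethyl-3-methylidene-2-oxo-2,3,3a,4,7,8,11,11a-octahydrocyclodeca[b]furan-4-yl (2R)-2-methylbutanoate
Product: 25 (3aS,4R,5Z,8S,9Z,11R,11aR)-8,11-dihydroxy-6,10-dimethyl-3-methylidene-2-oxo-2,3,3a,4,7,8,11,11a-octahydrocyclodeca[b]furan-4-yl (2R)-2-methylbutanoate
Conditions: HF·pyridine (excess), THF, 0 °C → rt
Reagents that add atoms: none
Why: Fluoride cleavage of the two secondary silyl ethers under mildly acidic conditions leaves the allylic ester, the α-methylene lactone and both Z-alkenes unchanged (global desilylation).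

**Compound list**

1 | methyl 3-methylbut-2-enoate | COC(=O)C=C(C)C | starting material
2 | [(1-methoxy-3-methylbuta-1,3-dien-1-yl)oxy]trimethylsilane | COC(O[Si](C)(C)C)=CC(C)=C | intermediate
3 | but-2-ynal | CC#CC=O | starting material
4 | Tol-BINAP-bound monovalent copper alkoxide of methyl (2Z,5S)-5-hydroxy-3-methyloct-2-en-6-ynoate | COC(=O)/C=C(/C)C[C@H](O[Cu])C#CC | intermediate
5 | (6S)-4-methyl-6-(prop-1-yn-1-yl)-5,6-dihydro-2H-pyran-2-one | O=C1C=C(C)C[C@H](O1)C#CC | intermediate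
6 | cyclic alkenylalanate of (2Z,5S)-3-methyloct-2-en-6-yne-1,5-diol (five-membered O–Al–C chelate, Al on the methyl-bearing alkene carbon, sodium counter-ions) | CC1=C[C@H](C/C(C)=C\C[O-])O[Al-]1(OCCOC)OCCOC.[Na+].[Na+] | intermediate
7 | (2Z,5S,6Z)-7-iodo-3-methylocta-2,6-diene-1,5-diol | OC/C=C(/C)C[C@H](O)/C=C(/C)I | intermediate
8 | (2Z,5S,6Z)-1,5-bis[(tert-butyldimethylsilyl)oxy]-7-iodo-3-methylocta-2,6-diene | CC(C)(C)[Si](C)(C)OC/C=C(/C)C[C@H](O[Si](C)(C)C(C)(C)C)/C=C(/C)I | intermediate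
9 | [(2E,4S,6Z)-4,8-bis[(tert-butyldimethylsilyl)oxy]-6-methylocta-2,6-dien-2-yl]lithium (lithium cis to C4) | CC(C)(C)[Si](C)(C)OC/C=C(/C)C[C@H](O[Si](C)(C)C(C)(C)C)/C=C(/C)[Li] | intermediate
10 | (2Z,4S,6Z)-4,8-bis[(tert-butyldimethylsilyl)oxy]-2,6-dimethylocta-2,6-dienal | CC(C)(C)[Si](C)(C)OC/C=C(/C)C[C@H](O[Si](C)(C)C(C)(C)C)/C=C(/C)C=O | intermediate
11 | furan-3-ylmethanol | OCc1ccoc1 | starting material
12 | tert-butyl(furan-3-ylmethoxy)dimethylsilane | CC(C)(C)[Si](C)(C)OCc1ccoc1 | intermediate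
13 | [3-({[tert-butyl(dimethyl)silyl]oxy}methyl)furan-2-yl]lithium | CC(C)(C)[Si](C)(C)OCc1ccoc1[Li] | intermediate
14 | tert-butyldimethyl({2-[(trimethylsilyl)oxy]furan-3-yl}methoxy)silane | CC(C)(C)[Si](C)(C)OCc1ccoc1O[Si](C)(C)C | intermediate
15 | 1-O-trimethylsilyl ether of 16 | CC(C)(C)[Si](C)(C)OCC1=C[C@H]([C@H](O[Si](C)(C)C)/C(C)=C\[C@@H](O[Si](C)(C)C(C)(C)C)C/C(C)=C\CO[Si](C)(C)C(C)(C)C)OC1=O | intermediate
16 | (5R)-3-{[(tert-butyldimethylsilyl)oxy]methyl}-5-[(1R,2Z,4S,6Z)-4,8-bis[(tert-butyldimethylsilyl)oxy]-1-hydroxy-2,6-dimethylocta-2,6-dien-1-yl]furan-2(5H)-one | CC(C)(C)[Si](C)(C)OCC1=C[C@H]([C@H](O)/C(C)=C\[C@@H](O[Si](C)(C)C(C)(C)C)C/C(C)=C\CO[Si](C)(C)C(C)(C)C)OC1=O | intermediate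
17 | (5R)-3-{[(tert-butyldimethylsilyl)oxy]methyl}-5-[(1R,2Z,4S,6Z)-1,4,8-tris[(tert-butyldimethylsilyl)oxy]-2,6-dimethylocta-2,6-dien-1-yl]furan-2(5H)-one | CC(C)(C)[Si](C)(C)OCC1=C[C@H]([C@H](O[Si](C)(C)C(C)(C)C)/C(C)=C\[C@@H](O[Si](C)(C)C(C)(C)C)C/C(C)=C\CO[Si](C)(C)C(C)(C)C)OC1=O | intermediate
18 | (5R)-5-[(1R,2Z,4S,6Z)-1,4-bis[(tert-butyldimethylsilyl)oxy]-8-hydroxy-2,6-dimethylocta-2,6-dien-1-yl]-3-(hydroxymethyl)furan-2(5H)-one | OCC1=C[C@H]([C@H](O[Si](C)(C)C(C)(C)C)/C(C)=C\[C@@H](O[Si](C)(C)C(C)(C)C)C/C(C)=C\CO)OC1=O | intermediate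
19 | (2Z,5S,6Z,8R)-5,8-bis[(tert-butyldimethylsilyl)oxy]-8-[(2R)-4-(hydroxymethyl)-5-oxo-2,5-dihydrofuran-2-yl]-3,7-dimethylocta-2,6-dienal | OCC1=C[C@H]([C@H](O[Si](C)(C)C(C)(C)C)/C(C)=C\[C@@H](O[Si](C)(C)C(C)(C)C)C/C(C)=C\C=O)OC1=O | intermediate
20 | (2Z,5S,6Z,8R)-8-[(2R)-4-(bromomethyl)-5-oxo-2,5-dihydrofuran-2-yl]-5,8-bis[(tert-butyldimethylsilyl)oxy]-3,7-dimethylocta-2,6-dienal | BrCC1=C[C@H]([C@H](O[Si](C)(C)C(C)(C)C)/C(C)=C\[C@@H](O[Si](C)(C)C(C)(C)C)C/C(C)=C\C=O)OC1=O | intermediate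
21 | allylchromium dichloride (trivalent chromium) derived from 20, CrCl2 unit on the exocyclic CH2 of the butenolide | Cl[Cr](Cl)CC1=C[C@H]([C@H](O[Si](C)(C)C(C)(C)C)/C(C)=C\[C@@H](O[Si](C)(C)C(C)(C)C)C/C(C)=C\C=O)OC1=O | intermediate
22 | (3aS,4R,5Z,8S,9Z,11R,11aR)-8,11-bis[(tert-butyldimethylsilyl)oxy]-4-hydroxy-6,10-dimethyl-3-methylidene-3a,4,7,8,11,11a-hexahydrocyclodeca[b]furan-2(3H)-one | C=C1C(=O)O[C@@H]2[C@@H]1[C@H](O)/C=C(/C)C[C@H](O[Si](C)(C)C(C)(C)C)/C=C(/C)[C@H]2O[Si](C)(C)C(C)(C)C | intermediate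
23 | (2R)-2-methylbutanoic acid | CC[C@@H](C)C(=O)O | starting material
24 | (3aS,4R,5Z,8S,9Z,11R,11aR)-8,11-bis[(tert-butyldimethylsilyl)oxy]-6,10-dimethyl-3-methylidene-2-oxo-2,3,3a,4,7,8,11,11a-octahydrocyclodeca[b]furan-4-yl (2R)-2-methylbutanoate | C=C1C(=O)O[C@@H]2[C@@H]1[C@H](OC(=O)[C@H](C)CC)/C=C(/C)C[C@H](O[Si](C)(C)C(C)(C)C)/C=C(/C)[C@H]2O[Si](C)(C)C(C)(C)C | intermediate
25 | (3aS,4R,5Z,8S,9Z,11R,11aR)-8,11-dihydroxy-6,10-dimethyl-3-methylidene-2-oxo-2,3,3a,4,7,8,11,11a-octahydrocyclodeca[b]furan-4-yl (2R)-2-methylbutanoate | C=C1C(=O)O[C@@H]2[C@@H]1[C@H](OC(=O)[C@H](C)CC)/C=C(/C)C[C@H](O)/C=C(/C)[C@H]2O | target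

**Step count and risks**

Total: 15 steps. Longest linear sequence: 13 steps (1–5 and 8–15, from methyl 3-methylbut-2-enoate).

The three steps most likely to fail:

Step 13 (ring closure). Risks are oligomerisation, attack through the CH2 terminus instead of C7, and the wrong C6 epimer if the macrocyclic chair is not the one assumed. The fallback sets out from 19 and returns at 22. The hydroxymethyl group of 19 is acetylated (Ac2O, pyridine) to the allylic acetate F8. The ring is then closed by umpolung allylation under zerovalent palladium catalysis: Pd(PPh3)4 with indium monoiodide (InI) in THF at high dilution converts the acetate through a π-allylpalladium species into the allylindium F9. This is formed only at low stationary concentration and adds to the enal through a closed transition state to give 22.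

Step 8 (vinylogous aldol). Risks are a modest threo:erythro ratio and weak catalyst control on a hindered Z-α-methyl enal. The fallback sets out from 10 and returns at 20, without the furan donor.
- Reagent-controlled Brown syn-alkoxyallylation of 10 with (Z)-γ-(4-methoxybenzyloxy)allyl-B(Ipc)2 (the antipode giving the 3R,4R adduct) gives the PMB-protected syn-diol F2.
- Silylation (TBSOTf, 2,6-lutidine) gives the silyl ether F3, and DDQ removes the PMB group to give the allylic alcohol F4.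
- Esterification with 2-(bromomethyl)acrylic acid (DCC, 5 mol % DMAP, −20 °C) gives the 2-(bromomethyl)acrylate F5.
- Ring-closing metathesis with the second-generation Grubbs catalyst (toluene, 60 °C) closes the butenolide with the bromide already in place, giving the bromomethylbutenolide F6.
- Aqueous HF in MeCN at 0 °C removes only the primary silyl ether, giving the primary alcohol F7, and Dess–Martin periodinane with NaHCO3 gives 20.

Step 2 (asymmetric vinylogous aldol/lactonisation). Risks are insufficient enantioselectivity with the small ynal and incomplete lactonisation. The fallback sets out from 3 and returns at 5. A hetero-Diels–Alder reaction of but-2-ynal with 1-methoxy-3-methylbuta-1,3-diene, catalysed by Jacobsen's tridentate Schiff-base chromium chloride catalyst (trivalent chromium, 4 Å molecular sieves, rt), gives the cyclic acetal F1. Its allylic acetal carbon is oxidised directly with pyridinium chlorochromate C5H5NH[CrO3Cl] in CH2Cl2 to lactone 5.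

Further compounds

F1 | step 2 | (2R,6S)-2-methoxy-4-methyl-6-(prop-1-yn-1-yl)-5,6-dihydro-2H-pyran | CO[C@H]1C=C(C)C[C@H](O1)C#CC
F2 | step 8 | (3R,4R,5Z,7S,9Z)-7,11-bis[(tert-butyldimethylsilyl)oxy]-3-[(4-methoxyphenyl)methoxy]-5,9-dimethylundeca-1,5,9-trien-4-ol | C=C[C@@H](OCc1ccc(OC)cc1)[C@H](O)/C(C)=C\[C@@H](O[Si](C)(C)C(C)(C)C)C/C(C)=C\CO[Si](C)(C)C(C)(C)C
F3 | step 8 | (3R,4R,5Z,7S,9Z)-4,7,11-tris[(tert-butyldimethylsilyl)oxy]-3-[(4-methoxyphenyl)methoxy]-5,9-dimethylundeca-1,5,9-triene | C=C[C@@H](OCc1ccc(OC)cc1)[C@H](O[Si](C)(C)C(C)(C)C)/C(C)=C\[C@@H](O[Si](C)(C)C(C)(C)C)C/C(C)=C\CO[Si](C)(C)C(C)(C)C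
F4 | step 8 | (3R,4R,5Z,7S,9Z)-4,7,11-tris[(tert-butyldimethylsilyl)oxy]-5,9-dimethylundeca-1,5,9-trien-3-ol | C=C[C@@H](O)[C@H](O[Si](C)(C)C(C)(C)C)/C(C)=C\[C@@H](O[Si](C)(C)C(C)(C)C)C/C(C)=C\CO[Si](C)(C)C(C)(C)C
F5 | step 8 | (3R,4R,5Z,7S,9Z)-4,7,11-tris[(tert-butyldimethylsilyl)oxy]-5,9-dimethylundeca-1,5,9-trien-3-yl 2-(bromomethyl)prop-2-enoate | C=C[C@@H](OC(=O)C(=C)CBr)[C@H](O[Si](C)(C)C(C)(C)C)/C(C)=C\[C@@H](O[Si](C)(C)C(C)(C)C)C/C(C)=C\CO[Si](C)(C)C(C)(C)C
F6 | step 8 | (5R)-3-(bromomethyl)-5-[(1R,2Z,4S,6Z)-1,4,8-tris[(tert-butyldimethylsilyl)oxy]-2,6-dimethylocta-2,6-dien-1-yl]furan-2(5H)-one | BrCC1=C[C@H]([C@H](O[Si](C)(C)C(C)(C)C)/C(C)=C\[C@@H](O[Si](C)(C)C(C)(C)C)C/C(C)=C\CO[Si](C)(C)C(C)(C)C)OC1=O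
F7 | step 8 | (5R)-3-(bromomethyl)-5-[(1R,2Z,4S,6Z)-1,4-bis[(tert-butyldimethylsilyl)oxy]-8-hydroxy-2,6-dimethylocta-2,6-dien-1-yl]furan-2(5H)-one | BrCC1=C[C@H]([C@H](O[Si](C)(C)C(C)(C)C)/C(C)=C\[C@@H](O[Si](C)(C)C(C)(C)C)C/C(C)=C\CO)OC1=O
F8 | step 13 | {(5R)-5-[(1R,2Z,4S,6Z)-1,4-bis[(tert-butyldimethylsilyl)oxy]-2,6-dimethyl-8-oxoocta-2,6-dien-1-yl]-2-oxo-2,5-dihydrofuran-3-yl}methyl acetate | CC(=O)OCC1=C[C@H]([C@H](O[Si](C)(C)C(C)(C)C)/C(C)=C\[C@@H](O[Si](C)(C)C(C)(C)C)C/C(C)=C\C=O)OC1=O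
F9 | step 13 | allylindium acetate iodide (trivalent indium) derived from F8, indium on the exocyclic CH2 of the butenolide | CC(=O)O[In](I)CC1=C[C@H]([C@H](O[Si](C)(C)C(C)(C)C)/C(C)=C\[C@@H](O[Si](C)(C)C(C)(C)C)C/C(C)=C\C=O)OC1=O
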